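Assumption: the target SMILES has no stereocentre and no stereodefined double bond. The compound (filixic acid PBP) is achiral, so there is no enantiomer to select. Enol and keto forms are drawn as in the given SMILES and interconvert freely.

## Retrosynthetic overview
1. Cut both aryl–CH2–C bonds last. This gives the central butanoylphloroglucinol (ring B), two C1 units (Mannich base / o-quinone methide) and two equivalents of propanoylfilicinic acid (ring A, used twice).
2. Ring A comes from a one-carbon ring expansion. The carbon of 1-diazobutan-2-one is inserted into the CO–CO bond of 3,3-dimethylcyclopentane-1,2,4-trione by a 1,2-acyl shift with loss of N2, and it brings the propanoyl group along.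
3. The five-membered trione comes from 3-methylbutan-2-one and dimethyl oxalate (Claisen, then Dieckmann). The diazoketone comes from propanoyl chloride and trimethylsilyldiazomethane.
4. Ring B comes from resorcinol by C5–H borylation/oxidation to phloroglucinol, then Friedel–Crafts butanoylation.
5. Ring order: the cyclopentane ring is formed first and then expanded to six-membered ring A. Ring B is aromatic from the start, and the final union forms no ring.

## Route

Step 1
Reactants: 1 3-methylbutan-2-one; 2 dimethyl oxalate
Product: 4 3,3-dimethylcyclopentane-1,2,4-trione (enol form: 4-hydroxy-2,2-dimethylcyclopent-4-ene-1,3-dione), via methyl 5-methyl-2,4-dioxohexanoate 3 (not isolated)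
Conditions: NaOMe (2.2 equiv), MeOH, 0 °C to rt; then toluene, distil off MeOH, 105 °C; 2 M HCl
Reagents that add atoms: none
Why: A crossed Claisen condensation at the methyl group of 1 gives 3, and a Dieckmann-type closure through the isopropyl methine (the classical ketone/oxalate route to cyclopentane-1,2,4-triones) follows, driven by removal of methanol and by the very stable enolate of 4; no stereocentre is formed.

Step 2
Reactants: 5 propanoyl chloride; 6 trimethylsilyldiazomethane
Product: 7 1-diazobutan-2-one
Conditions: 6 (2.0 M in hexanes, 1.3 equiv), MeCN/THF 1:1, 0 °C to rt; concentrate cold, short SiO2 plug, use as a CH2Cl2 solution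
Reagents that add atoms: none
Why: This is the Arndt–Eistert-type C-acylation of the nucleophilic diazo carbon by the acid chloride, after which chloride removes the silyl group to give the acyl diazomethane.

Step 3
Reactants: 4 3,3-dimethylcyclopentane-1,2,4-trione; 7 1-diazobutan-2-one
Product: 11 3,5-dihydroxy-4,4-dimethyl-2-propanoylcyclohexa-2,5-dien-1-one (propanoylfilicinic acid), via dichloroaluminium chelate 8 (not isolated), via oxido diazonium adduct 9 (not isolated), via dichloroaluminium enolate 10 (not isolated)
Conditions: MeAlCl2 (1.05 equiv), CH2Cl2, −78 to 0 °C; then 7 (1.2 equiv, slow addition), −40 °C to rt; 1 M HCl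
Reagents that add atoms: none
Why: Proposed new method: formal insertion of an acyl diazomethane carbon into the C1–C2 (CO–CO) bond of a cyclopentane-1,2,4-trione; the acidic enol protonolyses MeAlCl2 (CH4 leaves), so no Brønsted acid remains to O-alkylate with 7, and aluminium clamps the C1 enolate oxygen and the C2 ketone oxygen in five-membered chelate 8; C2=O lies outside the push–pull O–C1=C5–C4=O system and is the only electrophilic carbonyl, so the diazo carbon adds there to give 9; in 9 the rotamer with N2+ anti to the flat sp2 carbon C1 keeps the propanoyl group away from the CMe2 group, so C1 (the acyl/alkenyl carbon) and not the quaternary C3 shifts 1,2 to the diazonium carbon as N2 leaves, the ring grows from five to six members and the 2-acyl-1,3,5-trione is held as chelate 10 until the acid quench; driving forces are loss of N2, relief of the 1,2-dione repulsion and ring strain, and formation of the hydrogen-bonded β-triketone; the closest known reaction type is the Lewis-acid-promoted Tiffeneau–Demjanov-type (Büchner–Curtius–Schlotterbeck) homologation of cyclic ketones and isatins with α-diazo carbonyl compounds, together with the Roskamp β-dicarbonyl synthesis, neither of which has been shown for an acyl diazomethane on a cyclic vicinal-dione enol with selective acyl shift; no stereocentre is formed.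

Step 4
Reactants: 12 resorcinol
Product: 15 benzene-1,3,5-triol (phloroglucinol), via bis(boryloxy)benzene 13 (not isolated), via C5-borylated arene 14 (not isolated)
Conditions: pinacolborane HBpin (3.6 equiv), [Ir(OMe)(cod)]2 (1.5 mol %), 4,4'-di-tert-butyl-2,2'-bipyridine (3 mol %), THF, rt then 80 °C; then 30% aq H2O2, 0 °C to rt; 1 M HCl
Reagents that add atoms: hydrogen peroxide, OO
Why: O–H/B–H dehydrocoupling masks both phenols in the flask, the sterically ruled iridium-catalysed C–H borylation takes the only C–H without an ortho neighbour (C5), and peroxide oxidation (aryl shift from boron to oxygen) with hydrolysis gives the triol.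

Step 5
Reactants: 15 phloroglucinol; 16 butanoyl chloride
Product: 17 1-(2,4,6-trihydroxyphenyl)butan-1-one (butanoylphloroglucinol)
Conditions: AlCl3 (3.5 equiv), 16 (1.0 equiv), CH2Cl2/PhNO2, 0 to 45 °C; ice/2 M HCl
Reagents that add atoms: none
Why: This is a Friedel–Crafts acylation of a symmetrical, very electron-rich arene, and the first acyl group, chelated to aluminium, deactivates the ring against a second acylation.

Step 6
Reactants: 17 butanoylphloroglucinol; 18 N,N,N',N'-tetramethylmethanediamine; 11 propanoylfilicinic acid (2.05 equiv)
Product: 20 filixic acid PBP (target), via bis(dimethylaminomethyl) Mannich base 19 (not isolated)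
Conditions: 18 (2.3 equiv), 1,4-dioxane, rt to 40 °C, then evaporate volatiles; then 11 (2.05 equiv), AcOH (20 mol %), 1,4-dioxane, 80 °C, N2 sparge
Reagents that add atoms: none
Why: A double Mannich aminomethylation first fills both free positions of ring B, so B–CH2–B links cannot form and no free C1 electrophile remains after evaporation, then heat expels Me2NH to give the o-quinone methide, which the soft C6 carbon of 11 traps by Michael addition, twice; no stereocentre is formed.

## Compound list
1 | 3-methylbutan-2-one | CC(=O)C(C)C | starting material
2 | dimethyl oxalate | COC(=O)C(=O)OC | starting material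
3 | methyl 5-methyl-2,4-dioxohexanoate | COC(=O)C(=O)CC(=O)C(C)C | intermediate (not isolated)
4 | 3,3-dimethylcyclopentane-1,2,4-trione | CC1(C)C(=O)CC(=O)C1=O | intermediate
5 | propanoyl chloride | CCC(=O)Cl | starting material
6 | trimethylsilyldiazomethane | C[Si](C)(C)C=[N+]=[N-] | starting material
7 | 1-diazobutan-2-one | CCC(=O)C=[N+]=[N-] | intermediate
8 | dichloroaluminium enolate (O,O-chelate) of 4 | CC1(C)C(=O)C=C(O[Al](Cl)Cl)C1=O | intermediate (not isolated)
9 | C2 adduct of 7 to 8, cyclic aluminate with α-diazonium ketone side chain (racemic, transient) | CCC(=O)C([N+]#N)C12O[Al-](Cl)(Cl)OC1=CC(=O)C2(C)C | intermediate (not isolated)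
10 | dichloroaluminium enolate of 11 | CCC(=O)C1=C(O)C(C)(C)C(=O)C=C1O[Al](Cl)Cl | intermediate (not isolated)
11 | 3,5-dihydroxy-4,4-dimethyl-2-propanoylcyclohexa-2,5-dien-1-one (propanoylfilicinic acid) | CCC(=O)C1=C(O)C(C)(C)C(O)=CC1=O | intermediate
12 | resorcinol | Oc1cccc(O)c1 | starting material
13 | 1,3-bis[(4,4,5,5-tetramethyl-1,3,2-dioxaborolan-2-yl)oxy]benzene | CC1(C)OB(Oc2cccc(OB3OC(C)(C)C(C)(C)O3)c2)OC1(C)C | intermediate (not isolated)
14 | 5-(pinacolboryl) derivative of 13 | CC1(C)OB(Oc2cc(OB3OC(C)(C)C(C)(C)O3)cc(B3OC(C)(C)C(C)(C)O3)c2)OC1(C)C | intermediate (not isolated)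
15 | benzene-1,3,5-triol (phloroglucinol) | Oc1cc(O)cc(O)c1 | intermediate
16 | butanoyl chloride | CCCC(=O)Cl | starting material
17 | 1-(2,4,6-trihydroxyphenyl)butan-1-one | CCCC(=O)c1c(O)cc(O)cc1O | intermediate
18 | N,N,N',N'-tetramethylmethanediamine | CN(C)CN(C)C | starting material
19 | 1-[3,5-bis(dimethylaminomethyl)-2,4,6-trihydroxyphenyl]butan-1-one | CCCC(=O)c1c(O)c(CN(C)C)c(O)c(CN(C)C)c1O | intermediate (not isolated)
20 | filixic acid PBP, 2,2'-[(5-butanoyl-2,4,6-trihydroxybenzene-1,3-diyl)bis(methylene)]bis(3,5-dihydroxy-4,4-dimethyl-6-propanoylcyclohexa-2,5-dien-1-one), achiral | CCCC(=O)c1c(O)c(CC2=C(O)C(C)(C)C(O)=C(C(=O)CC)C2=O)c(O)c(CC2=C(O)C(C)(C)C(O)=C(C(=O)CC)C2=O)c1O | target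

## Step count and risks
Total step count: 6.
Longest linear sequence: 3 (steps 1, 3, 6; the branches 2, 3, 6 and 4, 5, 6 are equally long).

**Step 3 (the proposed new ring expansion).**
- Risks:
  - O-alkylation of the enol by 7.
  - Spiro-epoxide formation instead of the shift.
  - Migration of C3, which gives the 1,2-dione isomer.
  - Dipolar cycloaddition of 7 to the enedione.
- Fallback (known chemistry): it sets out from 15 (with 5) and comes back at 11.
  - Friedel–Crafts acylation of 15 with 5 (AlCl3, CH2Cl2/PhNO2) gives 1-(2,4,6-trihydroxyphenyl)propan-1-one F1.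
  - Dearomatising geminal C-methylation of this compound (iodomethane 2.2 equiv, NaOMe, MeOH, 0 °C to rt) gives 11.
  - 11 is separated from its less and more methylated homologues by chromatography and crystallisation.

**Step 6 (double methylene bridging).**
- Risks:
  - Retro-Mannich transfer of the CH2 unit and base-induced scrambling of the methylene bridges, which leads to A–CH2–A dimers.
  - An incomplete second coupling.
- Fallback: it sets out from 17 (with 11) and comes back at 20.
  - Double Vilsmeier–Haack formylation (POCl3, DMF, EtOAc) gives 5-butanoyl-2,4,6-trihydroxybenzene-1,3-dicarbaldehyde F2.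
  - L-Proline-catalysed Knoevenagel condensation with 11 (2.1 equiv) gives the bis(alkylidene) compound F3.
  - This bis(alkylidene) compound is reduced as it forms by Hantzsch ester (2.2 equiv, CH2Cl2, rt) to 20.
  - Each bridge is therefore made irreversibly under neutral conditions, with no formaldehyde equivalent present.

**Step 1 (ring closure at the hindered methine).**
- Risks:
  - The reaction stalls at 3.
  - A second oxalylation occurs at C5 of 4.
- Fallback: it sets out from 1 and comes back at 4, and it reverses the order of the two C–C bonds.
  - TMSCl, Et3N, DMF, 130 °C gives the more substituted silyl enol ether trimethyl[(3-methylbut-2-en-2-yl)oxy]silane F4, purified by distillation.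
  - ZnCl2-promoted C-acylation with methyl chlorooxoacetate (CH2Cl2, 0 °C) sets the quaternary carbon first and gives methyl 3,3-dimethyl-2,4-dioxopentanoate F5.
  - Dieckmann closure through the unhindered acetyl methyl group (KOtBu, THF, 0 °C; then HCl) gives 4.

## Further compounds
F1 | step 3 | 1-(2,4,6-trihydroxyphenyl)propan-1-one | CCC(=O)c1c(O)cc(O)cc1O
F2 | step 6 | 5-butanoyl-2,4,6-trihydroxybenzene-1,3-dicarbaldehyde | CCCC(=O)c1c(O)c(C=O)c(O)c(C=O)c1O
F3 | step 6 | bis(alkylidene) Knoevenagel adduct of F2 with two 11 (transient, alkene geometry not defined) | CCCC(=O)c1c(O)c(C=C2C(=O)C(C)(C)C(O)=C(C(=O)CC)C2=O)c(O)c(C=C2C(=O)C(C)(C)C(O)=C(C(=O)CC)C2=O)c1O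
F4 | step 1 | trimethyl[(3-methylbut-2-en-2-yl)oxy]silane | CC(O[Si](C)(C)C)=C(C)C
F5 | step 1 | methyl 3,3-dimethyl-2,4-dioxopentanoate | COC(=O)C(=O)C(C)(C)C(C)=O
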